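The ratio r of D charged to X charged, with a the fraction of X left, turns any reading into a clock for one-to-one second-order reaction: u = ln[(r − 1 + a)/(a r)]/(r − 1), which is rate constant × X charged × time and, at r of one, reads 1/a − 1.

| flask | X | D | remark | time |
|---|---|---|---|---|
| Sunday's | 22 mM | 18 mM | run made earlier |  |
| Tuesday's | 22 mM | 27 mM | run made earlier |  |
| Friday's | 22 mM | 34 mM | run made earlier |  |
| south-west | 22 mM | 22.0 mM |  | 3.0 d |
| north | 22 mM | 29.0 mM |  | 3.0 d |

| run | time / h | X / % | Q / % |
|---|---|---|---|
| Sunday's | 12.0 | 59.1 | 41.2 |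
| Sunday's | 25.0 | 51.0 | 49.2 |
| Sunday's | 40.0 | 44.4 | 55.9 |
| Sunday's | 48.0 | 42.7 | 57.9 |
| Tuesday's | 12.0 | 45.3 | 53.9 |
| Tuesday's | 25.0 | 37.3 | 63.0 |
| Tuesday's | 40.0 | 29.6 | 70.2 |
| Tuesday's | 48.0 | 26.3 | 72.8 |
| Friday's | 6.00 | 45.0 | 55.4 |
| Friday's | 20.0 | 31.9 | 68.4 |
| Friday's | 30.0 | 25.6 | 73.7 |
| Friday's | 48.0 | 18.8 | 81.3 |

(scatter of a reading: 0.3 percentage points)



1. part of the X that has reacted at the end, south-west
2. part of the X that has reacted at the end, north
3. what raising the concentration of D from its lowest to its highest value here does to the part of the X that has reacted (changes below 5 percentage points count as none) (it rises / no change / it falls)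

Tuesday's run has r = 1.23, and its readings put the clock at 1.19 after 25.0 h and 1.84 after 48.0 h. We carry that line on straight and get the clock at the asked time, 2.51.

Now turn the question round. One road to no change is both flasks nearly finished, within 5 percentage points of each other. South-west, at r of one, leaves 1/(1 + u), so that road asks for a clock near 19.0, and ours is less.

We reckon that south-west leaves 28.5 %. North, with r = 1.32, leaves 16.5 %. The gap of 12 points is wider than the margin.

The forecast gave 71 % (67.5 % to 74 %) reacted for south-west and 82 % (78.5 % to 85 %) for north, and for the trend it rises, noting that “it has a fast early phase and then slows”. Our reacted share for north stands above its figure.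

South-west gives 71.4 % reacted and north 82.1 %; over the range of D, it rises, by 11 points.

    X + D → E + Q (k = 0.00380 M⁻¹ s⁻¹)
    J ⇌ E, rate k2*(cs2 - [E]) while solid is left; crystals form when [E] > cs2 (solubility = 1.10 mM, k = 7.80 × 10⁻⁵ s⁻¹)
    D + E ⇌ Z, settled at all times (K = 2900 M⁻¹)
    2 D → L (k = 0.00120 M⁻¹ s⁻¹)

Our clock gave 28.5 % and 16.5 % of X left in south-west and north, and the flasks held 29 % and 18 %. In north, 2 D to L reached the midpoint of its turnover up to the asked time by 0.766 h and X + D by 0.122 d, while the growth of crystals J from dissolved E reached its midpoint by 1.26 d; north ended with free D at 2.90 % of its charge beside 3.53 mM of Z.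

In a flask like north with 88 mM of X, r is 0.330 and the clock, scaled by X charged, is 10.1, so 33.0 % should react, with D the limiting reagent. The computed flask gives 31.1 %, with free D at 0 %.

(The earlier runs and the new flask come from a simulation with constants of no real substance, noise included.)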